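Slow as these flasks look, I integrate no rate law for them; I count instead, and solve the two ends separately.

| flask | starting material | partner | remark | time |
|---|---|---|---|---|
| winter | 0.38 M | 0.15 M (fed, over 10 min) | run made earlier |  |
| spring | 0.12 M | 0.15 M (fed, over 10 min) | run made earlier |  |
| Wednesday's | 0.25 M | 0.150 M (fed, over 10 min) |  | 20 min |
| Saturday's | 0.25 M | 0.300 M (fed, over 10 min) |  | 20 min |

| run | time / min | starting material / % | product / % |
|---|---|---|---|
| winter | 1.50 | 93.7 | 0.9 |
| winter | 4.00 | 82.0 | 2.0 |
| winter | 8.00 | 58.6 | 10.8 |
| winter | 12.0 | 39.5 | 21.5 |
| spring | 3.00 | 71.6 | 3.1 |
| spring | 6.00 | 36.1 | 15.5 |
| spring | 10.0 | 8.7 | 34.4 |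
| spring | 12.0 | 5.1 | 42.8 |

(scatter of a reading: 0.5 percentage points)

1. part of the starting material that has reacted at the end, Wednesday's
2. part of the starting material that has reacted at the end, Saturday's
3. what raising the concentration of partner from its lowest to its highest value here does to the part of the starting material that has reacted (changes below 5 percentage points count as none) (it rises / no change / it falls)

- the numbers in the tables scatter by 0.5 percentage points (one standard deviation)
- a reading or a percentage of product counts all its forms, free or not
- what has gone from starting material into another species counts as reacted, even if it can come back
- a reading of starting material is of its free form alone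

I read the last row of each table. In the winter flask, where partner is the limiting reagent, 39.5% of the starting material stands at 12.0 min. That gives 1.53 as its take, the c(starting material) gone per c(partner) charged. The winter take is above one, so in that flask one partner accounts for more than one starting material.

The spring row shows the other end. With 1.25 partner per starting material, 5.1% stands at 12.0 min, so 94.9% has reacted. Its take of 0.759 therefore measures the charge of starting material, not what partner can do.

Now I join the ends: the part reacted is the take times c(partner)/c(starting material), capped at the whole charge. Wednesday's has 0.600 partner per starting material, so I reckon 92.0%. This borrows winter's reading at 12.0 min, earlier than Wednesday's 20 min, from a flask with more starting material. Saturday's has 1.20, and the product with the take passes one, so the cap applies and I reckon the whole charge. That lies 8 percentage points above my Wednesday figure, against a margin of 5 points, so I expect a rise, though a narrow one.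

The forecast, made separately, says 94%, 99.3% and it rises, on the ground that “partner is limiting and turns over”. Its Wednesday figure stands above mine.

The flasks give 88.3% for Wednesday's and 98.1% for Saturday's: it rises, by 9.8 points. The difference in c(partner) is the main reason for that rise.

    starting material + partner ⇌ intermediate (K = 196 /M, k = 9.98 /M/min)
    intermediate ⇌ product + by-product (K = 0.170 M, k = 0.129 /min)
    starting material + by-product ⇌ idle adduct A, settled at all times (K = 0.850 /M)
    starting material + product ⇌ idle adduct B, settled at all times (K = 77.2 /M)

Wednesday's take is 1.47. Without the joining of starting material and product to idle adduct B, Wednesday's flask reaches 61.6%, a take of 1.03, close to one; that capture is part of why the take exceeds one. A flask like Wednesday's with 0.037 M of partner reckons to 22.7% by winter's take, while it gives 27.7%, a take of 1.87.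

(The numbers in the tables are simulated for an exercise, noise included.)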